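**Assumption:** the SMILES is taken literally. It encodes (4S,5S,6R,8R,9R,10S,13R), that is H-5 on the same face as the C-19/C-20 lactone bridge (cis-fused rings A/B), 6-OH cis to H-5, 8-CH3 trans to H-5 and O-9 trans to C-20.

**Convention:** labdane numbering is used throughout, also for the carvone ring (C-5 to C-10). C-19 is the lactone carbonyl on C-4, C-20 the OCH2 on C-10, C-17 the methyl on C-8. β is the face of C-20 in the usual flat drawing.

## Retrosynthetic overview

1. Target ⇒ diene 24: one hydroxyl-directed hydrogenation sets C-8 and saturates C-14/C-15.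
2. 24 ⇒ hydroxy-butenolide 21: new trivalent-iodine dearomatising spiroetherification of a 2-silyloxyfuran forms O–C-13, the spiro tetrahydrofuran and the C-13 centre.
3. 21 ⇒ enone 16: vinyl addition to the C-9 ketone, then B-alkyl Suzuki coupling with 3-bromobutenolide; 6-OH from a singlet-oxygen [4+2] on a silyl dienol ether.
4. Ring A ⇒ lactone-enolate alkylation (C-3–C-4) on a trans-fused δ-lactone carrying an axial 3-halopropyl chain.
5. Lactone and quaternary C-10 ⇒ double α′-alkylation of (S)-carvone. Ring order: B (carvone) → δ-lactone → A → spiro ether and lactone ring together → saturation.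

## Route

Step 1
Reactants: 1 (S)-(+)-carvone; 2 1-chloro-3-iodopropane
Product: 3 (5S,6R)-6-(3-chloropropyl)-2-methyl-5-(prop-1-en-2-yl)cyclohex-2-en-1-one
Conditions: LiN(iPr)2, THF, −78 °C; then 2, DMPU, −78 → −30 °C
Reagents that add atoms: 1-chloro-3-iodopropane, ClCCCI
Why: Kinetic α′-enolate alkylation of carvone (SN2 at the C–I end, the chloride survives) puts the chain anti to the isopropenyl group, but this centre is planarised again in step 2 so only C-5 of (S)-carvone is carried on.

Step 2
Reactants: 3 6-(3-chloropropyl)carvone; 4 benzyl chloromethyl ether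
Product: 5 (5R,6S)-6-[(benzyloxy)methyl]-6-(3-chloropropyl)-2-methyl-5-(prop-1-en-2-yl)cyclohex-2-en-1-one
Conditions: LiN(iPr)2, THF, −78 °C; then 4, DMPU, −78 → −30 °C
Reagents that add atoms: benzyl chloromethyl ether, ClCOCc1ccccc1
Why: A second kinetic enolate C-alkylation builds quaternary C-10 with the BnOCH2 group (future C-20) entering anti to the pseudoaxial isopropenyl group, so the chloropropyl chain (C-1 to C-3) ends cis to the C-4 carbon, which later gives H-5 cis to C-20.

Step 3
Reactants: 5 dialkylated carvone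
Product: 7 6-[(benzyloxy)methyl]-6-(3-chloropropyl)-5-(1-hydroxypropan-2-yl)-2-methylcyclohex-2-en-1-one (ring centres as in 5; both C-4 epimers), via catechol boronate 6 (not isolated)
Conditions: catecholborane, RhCl(PPh3)3 (3 mol %), THF, 0 °C → rt; then H2O2, pH 7 phosphate buffer, EtOH, 0 °C
Reagents that add atoms: hydrogen peroxide, OO
Why: Rhodium-catalysed hydroboration with catecholborane (Männig–Nöth conditions) takes the 1,1-disubstituted alkene in preference to the hindered s-trans enone and gives the anti-Markovnikov alcohol after neutral oxidation; the new C-4 centre forms unselectively and is erased in step 8.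

Step 4
Reactants: 7 primary alcohol
Product: 8 2-{6-[(benzyloxy)methyl]-6-(3-chloropropyl)-4-methyl-5-oxocyclohex-3-en-1-yl}propanoic acid (C-4 epimers)
Conditions: TEMPO (cat.), PhI(OAc)2, MeCN/H2O, rt
Reagents that add atoms: water, O
Why: The oxoammonium oxidation runs through the aldehyde hydrate to the acid and leaves the enone, benzyl ether and alkyl chloride alone.

Step 5
Reactants: 8 carboxylic acid
Product: 10 8a-(3-chloropropyl)-4,7-dimethyl-4a,5-dihydro-1H-isochromene-3,8(4H,8aH)-dione (trans-fused; 4-CH3 equatorial), via hydroxy acid 9 (not isolated)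
Conditions: BCl3, CH2Cl2, −78 → −20 °C, then H2O; TsOH·H2O (cat.), PhH, reflux; DBU (cat.), PhMe, 60 °C
Reagents that add atoms: none
Why: BCl3 cleaves the benzyl ether, the 5-hydroxy acid lactonises under acid catalysis to the trans-fused δ-lactone (C-20 and C-4 are trans-diequatorial on ring B), and DBU equilibrates C-4 to the equatorial-methyl epimer, the axial one being syn-diaxial to the chain.

Step 6
Reactants: 10 chloro lactone enone
Product: 11 8a-(3-iodopropyl)-4,7-dimethyl-4a,5-dihydro-1H-isochromene-3,8(4H,8aH)-dione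
Conditions: NaI, acetone, reflux
Reagents that add atoms: sodium iodide, [Na+].[I-]
Why: Finkelstein exchange gives the iodide needed for the ring-closing alkylation.

Step 7
Reactants: 11 iodo lactone enone
Product: 12 8-[(tert-butyldimethylsilyl)oxy]-8a-(3-iodopropyl)-4,7-dimethyl-1,4,4a,8a-tetrahydro-3H-isochromen-3-one
Conditions: TBSOTf, Et3N, CH2Cl2, 0 °C
Reagents that add atoms: tert-butyldimethylsilyl trifluoromethanesulfonate, CC(C)(C)[Si](C)(C)OS(=O)(=O)C(F)(F)F
Why: Soft enolisation can only occur by γ-deprotonation (C-10 is quaternary) and gives the linear 1-silyloxy-1,3-diene, which masks the ketone for step 8 and is the diene for step 9.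

Step 8
Reactants: 12 silyl dienol ether iodide
Product: 13 9-[(tert-butyldimethylsilyl)oxy]-11,12,13,14,15,16-hexanor-5β-labda-6,8-dien-19,20-olide
Conditions: KN(SiMe3)2, THF, −78 → 0 °C
Reagents that add atoms: none
Why: Intramolecular 6-exo-tet alkylation of the lactone enolate (the only acidic C–H) by the axial iodopropyl chain closes ring A as a 3-oxabicyclo[3.3.1]nonanone, and quaternary C-4 can only form with C-3 cis to C-1, which gives the cis A/B fusion with H-5 cis to C-20.

Step 9
Reactants: 13 tricyclic silyl dienol ether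
Product: 16 6β-hydroxy-9-oxo-11,12,13,14,15,16-hexanor-5β-labd-7-en-19,20-olide, via endoperoxide 14 (not isolated), via hydroperoxide 15 (not isolated)
Conditions: O2, methylene blue (cat.), hν (red LED), CH2Cl2/MeOH 9:1, −78 °C; then PPh3, −78 °C → rt
Reagents that add atoms: oxygen (as singlet oxygen), O=O
Why: Singlet-oxygen [4+2] cycloaddition to the s-cis-locked silyloxydiene occurs on the convex β face anti to C-1 of ring A, so the C-6 oxygen is cis to H-5; methanol-assisted collapse of the silyl peroxyketal gives the 6-hydroperoxy enone, which PPh3 reduces to the alcohol.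

Step 10
Reactants: 16 hydroxy enone; 17 vinylmagnesium bromide
Product: 18 6β,9α-dihydroxy-13,14,15,16-tetranor-5β-labda-7,11-dien-19,20-olide
Conditions: CH2=CHMgBr, CeCl3, THF, −78 → −40 °C; aq NH4Cl
Reagents that add atoms: vinylmagnesium bromide, C=C[Mg]Br
Why: Organocerium 1,2-addition to the hindered enone spares the lactone and comes from the convex face anti to the axial C-10–C-1 bond, placing the vinyl group (C-11/C-12) β and the C-9 hydroxyl α.

Step 11
Reactants: 18 vinyl carbinol; 19 3-bromofuran-2(5H)-one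
Product: 21 6β,9α-dihydroxy-5β-labda-7,13-diene-19,20:16,15-diolide, via alkylborane 20 (not isolated)
Conditions: 9-BBN, THF, 0 °C → rt; then 19, PdCl2(dppf) (5 mol %), AsPh3, K3PO4, DMF/H2O, rt
Reagents that add atoms: 3-bromofuran-2(5H)-one, O=C1OCC=C1Br
Why: Anti-Markovnikov hydroboration of the vinyl group (the trisubstituted ring alkene is inert to 9-BBN) followed by B-alkyl Suzuki–Miyaura coupling with the α-bromobutenolide forms the C-12–C-13 bond without touching a stereocentre.

Step 12
Reactants: 21 hydroxy butenolide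
Product: 24 (13R)-6β-hydroxy-9α,13-epoxy-5β-labda-7,14-diene-19,20:16,15-diolide, via tris-silyl furan 22 (not isolated), via silyl ether 23 (not isolated)
Conditions: TMSOTf, Et3N, CH2Cl2, 0 °C; then (R,R)-ArI(OAc)2 (Ar = 2,6-bis[(1-methoxy-1-oxopropan-2-yl)oxy]phenyl), TMSOTf (cat.), CH2Cl2, −78 °C; then aq citric acid, THF, 0 °C
Reagents that add atoms: none
Why: Proposed new method: the 2-silyloxyfuran (the silyl enol form of the butenolide) attacks the Lewis-acid-activated trivalent iodine centre at C-15 and the tethered C-9 silyl ether oxygen then displaces the aryl-λ3-iodanyl hypernucleofuge in an SN2′ sense at C-13 (5-exo), giving the 3,3-disubstituted furan-2(3H)-one with loss of ArI and two TMSOAc; C-13 is set by the approach that turns the lactone C=O away from quaternary C-10 toward C-8, a bias the C2-symmetric lactate iodane is meant to reinforce; the closest known chemistry is the Kita-type dearomatising spirocyclisation of phenols with trivalent iodine (including lactate-iodane asymmetric variants) and the iodosylbenzene/BF3 γ-functionalisation of 2-silyloxyfurans.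

Step 13
Reactants: 24 spiro enol lactone
Product: 25 (4S,5S,6R,8R,9R,10S,13R)-6β-hydroxy-9α,13-epoxy-5β-labdane-19,20:16,15-diolide (target)
Conditions: H2 (10 bar), [Ir(cod)(PCy3)(py)]PF6 (10 mol %), CH2Cl2, rt
Reagents that add atoms: none
Why: Hydroxyl-directed homogeneous hydrogenation, in which the iridium catalyst bound to the 6β-OH delivers H2 to the convex β face of C-7=C-8 (the α face is covered by ring A), sets 8β-H/8α-CH3 and also saturates the enol-lactone C-14=C-15 bond.

## Compound list

1 | (S)-(+)-carvone, (5S)-2-methyl-5-(prop-1-en-2-yl)cyclohex-2-en-1-one | CC1=CC[C@H](C(C)=C)CC1=O | starting material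
2 | 1-chloro-3-iodopropane | ClCCCI | starting material
3 | (5S,6R)-6-(3-chloropropyl)-2-methyl-5-(prop-1-en-2-yl)cyclohex-2-en-1-one (chain trans to isopropenyl, major epimer) | CC1=CC[C@H](C(C)=C)[C@@H](CCCCl)C1=O | intermediate
4 | benzyl chloromethyl ether | ClCOCc1ccccc1 | starting material
5 | (5R,6S)-6-[(benzyloxy)methyl]-6-(3-chloropropyl)-2-methyl-5-(prop-1-en-2-yl)cyclohex-2-en-1-one (BnOCH2 trans, chloropropyl cis to isopropenyl) | CC1=CC[C@H](C(C)=C)[C@](COCc2ccccc2)(CCCCl)C1=O | intermediate
6 | catechol boronate of alcohol 7 (not isolated; C-4 epimers, centre left open) | CC1=CC[C@H](C(C)CB2Oc3ccccc3O2)[C@](COCc4ccccc4)(CCCCl)C1=O | intermediate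
7 | 6-[(benzyloxy)methyl]-6-(3-chloropropyl)-5-(1-hydroxypropan-2-yl)-2-methylcyclohex-2-en-1-one (ring centres as in 5; C-4 epimers, centre left open) | CC1=CC[C@H](C(C)CO)[C@](COCc2ccccc2)(CCCCl)C1=O | intermediate
8 | 2-{6-[(benzyloxy)methyl]-6-(3-chloropropyl)-4-methyl-5-oxocyclohex-3-en-1-yl}propanoic acid (C-4 epimers, centre left open) | CC1=CC[C@H](C(C)C(=O)O)[C@](COCc2ccccc2)(CCCCl)C1=O | intermediate
9 | 2-[6-(3-chloropropyl)-6-(hydroxymethyl)-4-methyl-5-oxocyclohex-3-en-1-yl]propanoic acid (not isolated; C-4 epimers, centre left open) | CC1=CC[C@H](C(C)C(=O)O)[C@](CO)(CCCCl)C1=O | intermediate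
10 | 8a-(3-chloropropyl)-4,7-dimethyl-4a,5-dihydro-1H-isochromene-3,8(4H,8aH)-dione (trans ring fusion: H-4a and the 8a chain on opposite faces; 4-CH3 equatorial, on the face opposite to the chain) | CC1=CC[C@@H]2[C@@H](C)C(=O)OC[C@@]2(CCCCl)C1=O | intermediate
11 | 8a-(3-iodopropyl)-4,7-dimethyl-4a,5-dihydro-1H-isochromene-3,8(4H,8aH)-dione (stereochemistry as in 10) | CC1=CC[C@@H]2[C@@H](C)C(=O)OC[C@@]2(CCCI)C1=O | intermediate
12 | 8-[(tert-butyldimethylsilyl)oxy]-8a-(3-iodopropyl)-4,7-dimethyl-1,4,4a,8a-tetrahydro-3H-isochromen-3-one (stereochemistry as in 10) | CC1=C(O[Si](C)(C)C(C)(C)C)[C@]2(CCCI)COC(=O)[C@H](C)[C@H]2C=C1 | intermediate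
13 | 9-[(tert-butyldimethylsilyl)oxy]-11,12,13,14,15,16-hexanor-5β-labda-6,8-dien-19,20-olide (rings A/B cis, H-5 cis to C-20) | CC1=C(O[Si](C)(C)C(C)(C)C)[C@]23CCC[C@](C)(C(=O)OC2)[C@H]3C=C1 | intermediate
14 | 9α-[(tert-butyldimethylsilyl)oxy]-6β,9β-epidioxy-11,12,13,14,15,16-hexanor-5β-labd-7-en-19,20-olide (not isolated) | CC1=C[C@H]2OO[C@]1(O[Si](C)(C)C(C)(C)C)[C@]34CCC[C@](C)(C(=O)OC3)[C@@H]24 | intermediate
15 | 6β-hydroperoxy-9-oxo-11,12,13,14,15,16-hexanor-5β-labd-7-en-19,20-olide (not isolated) | CC1=C[C@@H](OO)[C@H]2[C@]3(CCC[C@]2(C)C(=O)OC3)C1=O | intermediate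
16 | 6β-hydroxy-9-oxo-11,12,13,14,15,16-hexanor-5β-labd-7-en-19,20-olide (6-OH cis to H-5) | CC1=C[C@@H](O)[C@H]2[C@]3(CCC[C@]2(C)C(=O)OC3)C1=O | intermediate
17 | vinylmagnesium bromide | C=C[Mg]Br | starting material
18 | 6β,9α-dihydroxy-13,14,15,16-tetranor-5β-labda-7,11-dien-19,20-olide (9-vinyl β, 9-OH α) | CC1=C[C@@H](O)[C@H]2[C@]3(CCC[C@]2(C)C(=O)OC3)[C@@]1(O)C=C | intermediate
19 | 3-bromofuran-2(5H)-one | O=C1OCC=C1Br | starting material
20 | 12-(9-borabicyclo[3.3.1]nonan-9-yl)-6β,9α-dihydroxy-13,14,15,16-tetranor-5β-labd-7-en-19,20-olide (not isolated) | CC1=C[C@@H](O)[C@H]2[C@]3(CCC[C@]2(C)C(=O)OC3)[C@@]1(O)CCB1C2CCCC1CCC2 | intermediate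
21 | 6β,9α-dihydroxy-5β-labda-7,13-diene-19,20:16,15-diolide (α-substituted butenolide) | CC1=C[C@@H](O)[C@H]2[C@]3(CCC[C@]2(C)C(=O)OC3)[C@@]1(O)CCC1=CCOC1=O | intermediate
22 | 6β,9α,16-tris(trimethylsilyloxy)-15,16-epoxy-5β-labda-7,13(16),14-trien-19,20-olide (2-silyloxyfuran; not isolated) | CC1=C[C@@H](O[Si](C)(C)C)[C@H]2[C@]3(CCC[C@]2(C)C(=O)OC3)[C@@]1(O[Si](C)(C)C)CCc1ccoc1O[Si](C)(C)C | intermediate
23 | (13R)-6β-(trimethylsilyloxy)-9α,13-epoxy-5β-labda-7,14-diene-19,20:16,15-diolide (not isolated) | CC1=C[C@@H](O[Si](C)(C)C)[C@H]2[C@]3(CCC[C@]2(C)C(=O)OC3)[C@@]12CC[C@]1(C=COC1=O)O2 | intermediate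
24 | (13R)-6β-hydroxy-9α,13-epoxy-5β-labda-7,14-diene-19,20:16,15-diolide | CC1=C[C@@H](O)[C@H]2[C@]3(CCC[C@]2(C)C(=O)OC3)[C@@]12CC[C@]1(C=COC1=O)O2 | intermediate
25 | (4S,5S,6R,8R,9R,10S,13R)-6β-hydroxy-9α,13-epoxy-5β-labdane-19,20:16,15-diolide (8α-CH3) | C[C@@H]1C[C@@H](O)[C@H]2[C@]3(CCC[C@]2(C)C(=O)OC3)[C@@]12CC[C@]1(CCOC1=O)O2 | target

## Step count and risks

Total steps: 13. Longest linear sequence: 13 steps, from 1 to 25.

Steps most likely to fail:

**Step 12 (the proposed new spiroetherification).** Possible failures are acetate capture at C-15, ionisation of the allylic C-9 silyl ether, or the wrong face at C-13. The sense of induction of the (R,R)-iodane is not known for this substrate and must be checked on the first run. The fallback uses known chemistry and sets out from butenolide 21. Conjugate reduction with NaBH4/NiCl2·6H2O in MeOH gives the saturated γ-lactone F1 as both C-13 epimers. LiN(SiMe3)2 (3.3 equiv) then CBr4 at −78 °C brominates the only enolisable position (C-13; C-4 is quaternary) to give the α-bromolactone F2, which is not isolated. On warming to 0 °C the C-9 alkoxide displaces the tertiary α-bromide (intramolecular Williamson etherification, 5-exo-tet) and gives the spiro ether F3 together with its C-13 epimer, which is removed by chromatography. F3 is hydrogenated under the step 13 conditions and so comes back to the route at target 25. The cost is the loss of the unwanted C-13 epimer.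

**Step 9 (singlet-oxygen γ-hydroxylation).** Possible failures are ene or dioxetane pathways and messy collapse of the silyl peroxyketal.

**Step 11 (hydroboration and B-alkyl Suzuki coupling).** Possible failures are slow coupling of the base-sensitive bromobutenolide, or oxa-Michael closure of the product under base. The fallback sets out from hydroxy enone 16. CH2=CHCH2MgBr/CeCl3 at −78 °C adds an allyl group from the β face to give the allyl carbinol F4. Cross-metathesis with α-methylene-γ-butyrolactone (second-generation Hoveyda–Grubbs catalyst, CH2Cl2, 40 °C) gives the (E)-alkylidene lactone F5. RhCl3·3H2O in EtOH at 70 °C moves the exocyclic double bond into the lactone ring and the route is rejoined at butenolide 21.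

## Further compounds

F1 | step 12 | 6β,9α-dihydroxy-5β-labd-7-ene-19,20:16,15-diolide (both C-13 epimers, centre left open) | CC1=C[C@@H](O)[C@H]2[C@]3(CCC[C@]2(C)C(=O)OC3)[C@@]1(O)CCC1CCOC1=O
F2 | step 12 | 13-bromo-6β,9α-dihydroxy-5β-labd-7-ene-19,20:16,15-diolide (not isolated; C-13 left open) | CC1=C[C@@H](O)[C@H]2[C@]3(CCC[C@]2(C)C(=O)OC3)[C@@]1(O)CCC1(Br)CCOC1=O
F3 | step 12 | (13R)-6β-hydroxy-9α,13-epoxy-5β-labd-7-ene-19,20:16,15-diolide | CC1=C[C@@H](O)[C@H]2[C@]3(CCC[C@]2(C)C(=O)OC3)[C@@]12CC[C@]1(CCOC1=O)O2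
F4 | step 11 | 6β,9α-dihydroxy-14,15,16-trinor-5β-labda-7,12-dien-19,20-olide (9-allyl β) | CC1=C[C@@H](O)[C@H]2[C@]3(CCC[C@]2(C)C(=O)OC3)[C@@]1(O)CC=C
F5 | step 11 | (12E)-6β,9α-dihydroxy-5β-labda-7,12-diene-19,20:16,15-diolide | CC1=C[C@@H](O)[C@H]2[C@]3(CCC[C@]2(C)C(=O)OC3)[C@@]1(O)C/C=C1\CCOC1=O
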